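(The rate constants were chosen freely; no experiment stands behind them.)

The ratio that opens the books is the rate at which substrate goes to the intermediate over the rate at which it goes to self-condensation product, 0.281 at the charge, and from there I follow one molecule of substrate through its forks.

    substrate → intermediate (k1 = 0.0488 h⁻¹)
    first nucleophile + intermediate → target (k2 = 85.3 M⁻¹ h⁻¹)
    second nucleophile + intermediate → other capture product (k3 = 77.2 M⁻¹ h⁻¹)
    intermediate → solvolysis product (k4 = 2.23 h⁻¹)
    first nucleophile + protic impurity → quenched reagent (k5 = 57.0 M⁻¹ h⁻¹)
    2 substrate → self-condensation product (k6 = 4.34 M⁻¹ h⁻¹)
    intermediate → side product (k7 = 3.58 h⁻¹)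

all flasks: substrate 20 mM; first nucleophile 20.0 mM; protic impurity 4.00 mM; time 2.5 d
- ochre: second nucleophile 4.00 mM
- grey: second nucleophile 8.00 mM
- green: second nucleophile 15.0 mM

- in percentages every species weighs as the substrate in it: one self-condensation product counts as two
- where a step has two of a species, its rate is k times that concentration squared, and two are used at each turn
- "hardly changes" means that all values lie within two and a half points (for a concentration: within two and a half percent of the largest)
- run time (ochre): 2.5 d

- amount of target at the end, in percent of the substrate charged for ochre, grey, green, in this order
- the course of these numbers from the first flask to the last (falls all the way / rises, then falls / hardly changes / rises all the way / falls, then rises)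

I keep the ledger in percent of the substrate charged.

1. First fork. Neither loss of substrate has a nucleophile on its left, so I integrate the two together. By the end, 41.4% has entered the intermediate, 1.23% is still substrate, and 57.4% is self-condensation product.

2. Impurity. First nucleophile meets it at 1.14 h⁻¹, faster than substrate feeds the intermediate at 0.0488 h⁻¹. So I book the impurity off early, which leaves c(first nucleophile) at 16.0 mM. It stands higher at first and lower later, but I hold it constant.

3. Second fork. An intermediate molecule leaves by solvolysis and side product at 5.81 h⁻¹ together, and by first nucleophile at a pseudo-first-order 1.36 h⁻¹. In ochre, second nucleophile adds 0.309 h⁻¹, making 7.48 h⁻¹ in sum. The rate of capture by first nucleophile over the sum of the rates out of the intermediate is 0.182 in ochre, and I call it the target chance. It is 0.175 in grey and 0.164 in green.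

4. Closing the books for ochre. The 41.4% from the first fork divides into target 7.53%, side product 19.8%, solvolysis product 12.3% and other capture product 1.71%.

5. My row. Target is 7.53% in ochre, 7.24% in grey and 6.79% in green. That is a fall of 0.77 percentage points, inside the margin for that course, so I say it hardly changes.

6. The forecast gives 7.4%, 7.2%, 6.7% and hardly changes, on the ground that “capture is a minority path”. Its ochre figure is lower than mine, and its shape is the same.

7. The flasks give 7.40%, 7.13%, 6.69%, and the course hardly changes.

In ochre at 2.50 d, the two exits without a nucleophile run at 5.81 h⁻¹, faster than first nucleophile at 1.24 h⁻¹ with 73% of its charge left, and the target's reading among the 4 products of the intermediate is 0.179 against a target chance of 0.182. In green the same reading is 0.162 against 0.164, and the target's local order in second nucleophile is −0.13, where the target chance gives −0.139.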